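## Retrosynthetic overview
1. Acid ⇐ ethyl ester ⇐ C5–CH3 bond. AlMe3 adds to the peroxycarbenium ion of a 5-methoxy-1,2-dioxolane, and C3 steers C5 to the cis-dimethyl arrangement.
2. E-C10=C11 ⇐ Julia–Kocienski olefination of the dioxolane aldehyde with a phenyltetrazolyl sulfone made from 5-bromopent-1-ene, styrene and phenyltetrazolethiol.
3. The only ring, the 1,2-dioxolane, ⇐ 5-exo conjugate addition of a C5 hydroperoxide to the Δ2-enoate, as presumed in the sponge. A chiral bifunctional catalyst sets C3.
4. The C5 hydroperoxy ketal and the C10 aldehyde ⇐ one methanolic ozonolysis of a skipped triene ester, which cleaves C5=CH2 and the prenyl group and keeps the enoate.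
5. Triene ester ⇐ (R)-citronellal (brings C7) by alkyne homologation, α-hydroalumination and allyl coupling with a C5 bromo enoate.

Assumption: the allylic bromide is used as the pure E isomer (commercial E/Z mixtures can be distilled apart), and the squaramide pseudo-enantiomer (both commercial) that gives 3R is identified by experiment.

## Route

Step 1
Reactants: 1 (R)-citronellal
Product: 2 (4R)-4,8-dimethylnon-7-en-1-yne
Conditions: dimethyl (1-diazo-2-oxopropyl)phosphonate, K2CO3, MeOH, 0 °C to rt
Reagents that add atoms: dimethyl (1-diazo-2-oxopropyl)phosphonate, COP(=O)(OC)C(=[N+]=[N-])C(C)=O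
Why: Seyferth–Gilbert homologation in the Ohira–Bestmann variant turns the aldehyde into the terminal alkyne under mild carbonate conditions, under which the β-stereocentre (C7 of the target, taken from the chiral pool) cannot epimerise and the trisubstituted alkene is inert.

Step 2
Reactants: 2 (4R)-4,8-dimethylnon-7-en-1-yne; 3 ethyl (E)-4-bromo-3-methylbut-2-enoate
Product: 5 ethyl (2E,7R)-3,7,11-trimethyl-5-methylidenedodeca-2,10-dienoate, via alkenylalane 4 (not isolated)
Conditions: i-Bu2AlH (1.05 equiv), Ni(dppp)Cl2 (3 mol %), THF, 0 °C to rt; then 3, Pd(PPh3)4 (5 mol %), THF, rt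
Reagents that add atoms: none
Why: Nickel-catalysed α-selective (Markovnikov) hydroalumination puts aluminium on the internal alkyne carbon, and the alkenylalane then undergoes a Negishi-type Pd-catalysed alkenyl–allyl cross-coupling at the unhindered CH2 terminus of 3, which keeps the E-enoate conjugated and forms no stereocentre.

Step 3
Reactants: 5 ethyl (2E,7R)-3,7,11-trimethyl-5-methylidenedodeca-2,10-dienoate
Product: 7 ethyl 2-[(3R)-5-methoxy-3-methyl-5-[(2R)-2-methyl-5-oxopentyl]-1,2-dioxolan-3-yl]acetate (both C5 epimers), via hydroperoxy ketal 6 (not isolated)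
Conditions: O3, CH2Cl2/MeOH 4:1, NaHCO3, Sudan Red 7B as end-point dye, −78 °C; N2 purge, cold aqueous wash, swap to toluene (never to dryness); quinine- or quinidine-derived 3,5-bis(trifluoromethyl)phenyl squaramide (10 mol %, the pseudo-enantiomer that gives 3R), toluene, −20 °C
Reagents that add atoms: ozone, [O-][O+]=O; methanol, CO
Why: Proposed new method: Criegee ozonolysis in methanol cleaves only the two electron-rich alkenes (the enoate reacts far more slowly) and MeOH traps the more substituted carbonyl oxides, so one operation gives the C10 aldehyde and the C5 α-methoxy hydroperoxide 6 (both known reaction types); the squaramide then activates the OOH with its quinuclidine base and binds the ester carbonyl with its NH donors, so that the biomimetic 5-exo-trig peroxa-Michael addition to the geometrically fixed E-enoate takes place on one face and sets C3 as R, whatever the C5 configuration, which is erased in step 8; the closest known reactions are the amine-promoted racemic cyclisation of hydroperoxy ketals onto enoates and the bifunctional-base-catalysed enantioselective intramolecular oxa-Michael addition of alcohols to α,β-unsaturated esters.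

Step 4
Reactants: 8 5-bromopent-1-ene; 9 styrene
Product: 10 (E)-(5-bromopent-1-en-1-yl)benzene
Conditions: second-generation Grubbs catalyst (2 mol %), styrene (3 equiv), CH2Cl2, 40 °C
Reagents that add atoms: none
Why: Olefin cross-metathesis of an unhindered terminal alkene with excess styrene is driven by loss of ethene and gives the conjugated E-styrene almost exclusively under thermodynamic control.

Step 5
Reactants: 10 (E)-(5-bromopent-1-en-1-yl)benzene; 11 1-phenyl-1H-tetrazole-5-thiol
Product: 12 1-phenyl-5-{[(4E)-5-phenylpent-4-en-1-yl]sulfanyl}-1H-tetrazole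
Conditions: K2CO3, acetone, 56 °C
Reagents that add atoms: none
Why: SN2 S-alkylation of the soft thiolate by the primary bromide is fast and leaves the styrene untouched.

Step 6
Reactants: 12 1-phenyl-5-{[(4E)-5-phenylpent-4-en-1-yl]sulfanyl}-1H-tetrazole
Product: 13 1-phenyl-5-{[(4E)-5-phenylpent-4-en-1-yl]sulfonyl}-1H-tetrazole
Conditions: 30% H2O2, (NH4)6Mo7O24·4H2O (10 mol %), EtOH, 0 °C to rt
Reagents that add atoms: hydrogen peroxide, OO
Why: Molybdate-catalysed peroxide oxidation transfers two oxygens to sulfur much faster than it epoxidises a 1,2-disubstituted alkene, which is the standard entry to Julia–Kocienski sulfones.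

Step 7
Reactants: 7 ethyl 2-[(3R)-5-methoxy-3-methyl-5-[(2R)-2-methyl-5-oxopentyl]-1,2-dioxolan-3-yl]acetate; 13 1-phenyl-5-{[(4E)-5-phenylpent-4-en-1-yl]sulfonyl}-1H-tetrazole
Product: 15 ethyl 2-[(3R)-5-methoxy-3-methyl-5-[(2R,5E,9E)-2-methyl-10-phenyldeca-5,9-dien-1-yl]-1,2-dioxolan-3-yl]acetate (both C5 epimers), via potassiated sulfone 14 (not isolated)
Conditions: 13, KN(SiMe3)2, DME, −60 °C, 30 min; then 7, −60 °C to rt
Reagents that add atoms: none
Why: Julia–Kocienski olefination of an unbranched aldehyde with a pre-metalated phenyltetrazolyl sulfone (potassium counter-ion, DME) gives the E-alkene with high selectivity, and the fully substituted peroxy ketal has no hydrogen on its oxygen-bearing carbons, so it resists base-induced fragmentation while the carbanion adds to the aldehyde faster than it enolises the ester.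

Step 8
Reactants: 15 ethyl 2-[(3R)-5-methoxy-3-methyl-5-[(2R,5E,9E)-2-methyl-10-phenyldeca-5,9-dien-1-yl]-1,2-dioxolan-3-yl]acetate
Product: 17 ethyl 2-[(3R,5R)-3,5-dimethyl-5-[(2R,5E,9E)-2-methyl-10-phenyldeca-5,9-dien-1-yl]-1,2-dioxolan-3-yl]acetate, via peroxycarbenium ion 16 (not isolated)
Conditions: AlMe3 (3 equiv), CH2Cl2, −78 to −20 °C
Reagents that add atoms: trimethylaluminium, C[Al](C)C
Why: Proposed new method: AlMe3 abstracts the exocyclic methoxide from either C5 epimer to give the same planar, oxygen-stabilised peroxycarbenium ion 16, and methyl is delivered to the ring face opposite the AlMe3-complexed CH2CO2Et arm on C3 (1,3-induction across the envelope), which places the new methyl cis to the C3 methyl and sets C5 as R, any 5-epimer being a separable trans-dioxolane; the closest known reactions are the Lewis-acid-mediated substitution of 3-alkoxy-1,2-dioxolanes by silyl ketene acetals or allylsilanes via peroxycarbenium ions and the C-methylation of peroxy acetals and cyclic ketals with AlMe3, both of which leave the O–O bond intact.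

Step 9
Reactants: 17 ethyl 2-[(3R,5R)-3,5-dimethyl-5-[(2R,5E,9E)-2-methyl-10-phenyldeca-5,9-dien-1-yl]-1,2-dioxolan-3-yl]acetate
Product: 19 2-[(3R,5R)-3,5-dimethyl-5-[(2R,5E,9E)-2-methyl-10-phenyldeca-5,9-dien-1-yl]-1,2-dioxolan-3-yl]acetic acid, via lithium carboxylate 18 (not isolated)
Conditions: LiOH, THF/MeOH/H2O, 0 °C to rt; then 1 M HCl
Reagents that add atoms: lithium hydroxide, [Li+].[OH-]
Why: Saponification of the unhindered ethyl ester is faster than enolisation and retro-Michael opening, and the tetrasubstituted dioxolane cannot undergo Kornblum–DeLaMare cleavage, so C3, C5 and C7 are kept.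

## Compound list
1 | (R)-citronellal | C[C@H](CCC=C(C)C)CC=O | starting material
2 | (4R)-4,8-dimethylnon-7-en-1-yne | C[C@H](CCC=C(C)C)CC#C | intermediate
3 | ethyl (E)-4-bromo-3-methylbut-2-enoate | BrC/C(C)=C/C(=O)OCC | starting material
4 | diisobutyl[(4R)-4,8-dimethylnona-1,7-dien-2-yl]aluminium | C[C@H](CCC=C(C)C)CC(=C)[Al](CC(C)C)CC(C)C | intermediate
5 | ethyl (2E,7R)-3,7,11-trimethyl-5-methylidenedodeca-2,10-dienoate | C[C@H](CCC=C(C)C)CC(=C)C/C(C)=C/C(=O)OCC | intermediate
6 | ethyl (2E,7R)-5-hydroperoxy-5-methoxy-3,7-dimethyl-10-oxodec-2-enoate (both C5 epimers) | C[C@H](CCC=O)CC(OC)(OO)C/C(C)=C/C(=O)OCC | intermediate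
7 | ethyl 2-[(3R)-5-methoxy-3-methyl-5-[(2R)-2-methyl-5-oxopentyl]-1,2-dioxolan-3-yl]acetate (both C5 epimers) | C[C@H](CCC=O)CC1(OC)C[C@](C)(CC(=O)OCC)OO1 | intermediate
8 | 5-bromopent-1-ene | C=CCCCBr | starting material
9 | styrene | C=Cc1ccccc1 | starting material
10 | (E)-(5-bromopent-1-en-1-yl)benzene | BrCCC/C=C/c1ccccc1 | intermediate
11 | 1-phenyl-1H-tetrazole-5-thiol | Sc1nnnn1-c1ccccc1 | starting material
12 | 1-phenyl-5-{[(4E)-5-phenylpent-4-en-1-yl]sulfanyl}-1H-tetrazole | c1ccccc1/C=C/CCCSc1nnnn1-c1ccccc1 | intermediate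
13 | 1-phenyl-5-{[(4E)-5-phenylpent-4-en-1-yl]sulfonyl}-1H-tetrazole | O=S(=O)(CCC/C=C/c1ccccc1)c1nnnn1-c1ccccc1 | intermediate
14 | potassium salt of α-deprotonated 13 | [K+].O=S(=O)([CH-]CC/C=C/c1ccccc1)c1nnnn1-c1ccccc1 | intermediate
15 | ethyl 2-[(3R)-5-methoxy-3-methyl-5-[(2R,5E,9E)-2-methyl-10-phenyldeca-5,9-dien-1-yl]-1,2-dioxolan-3-yl]acetate (both C5 epimers) | C[C@H](CC/C=C/CC/C=C/c1ccccc1)CC1(OC)C[C@](C)(CC(=O)OCC)OO1 | intermediate
16 | (3R)-3-(2-ethoxy-2-oxoethyl)-3-methyl-5-[(2R,5E,9E)-2-methyl-10-phenyldeca-5,9-dien-1-yl]-1,2-dioxolan-5-ylium (peroxycarbenium ion) | C[C@H](CC/C=C/CC/C=C/c1ccccc1)CC=1C[C@](C)(CC(=O)OCC)O[O+]=1 | intermediate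
17 | ethyl 2-[(3R,5R)-3,5-dimethyl-5-[(2R,5E,9E)-2-methyl-10-phenyldeca-5,9-dien-1-yl]-1,2-dioxolan-3-yl]acetate | C[C@H](CC/C=C/CC/C=C/c1ccccc1)C[C@]1(C)C[C@](C)(CC(=O)OCC)OO1 | intermediate
18 | lithium 2-[(3R,5R)-3,5-dimethyl-5-[(2R,5E,9E)-2-methyl-10-phenyldeca-5,9-dien-1-yl]-1,2-dioxolan-3-yl]acetate | [Li+].C[C@H](CC/C=C/CC/C=C/c1ccccc1)C[C@]1(C)C[C@](C)(CC(=O)[O-])OO1 | intermediate
19 | 2-[(3R,5R)-3,5-dimethyl-5-[(2R,5E,9E)-2-methyl-10-phenyldeca-5,9-dien-1-yl]-1,2-dioxolan-3-yl]acetic acid | C[C@H](CC/C=C/CC/C=C/c1ccccc1)C[C@]1(C)C[C@](C)(CC(=O)O)OO1 | target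

## Step count and risks
Total steps: 9. Longest linear sequence: 6 (steps 1, 2, 3, 7, 8, 9).

**Step 3 (most likely to fail).** The ozone dose may touch the enoate. More seriously, the catalyst may not override the two C5 epimers, and a low C3 selectivity would give ring-enantiomeric diastereomers that are hard to separate.

The fallback replaces asymmetric catalysis by a late kinetic resolution. It sets out from 6 and comes back at 19.
- Crude 6 is cyclised with Et2NH in CF3CH2OH. This gives 7 together with its C3 epimer, ethyl 2-[(3S)-5-methoxy-3-methyl-5-[(2R)-2-methyl-5-oxopentyl]-1,2-dioxolan-3-yl]acetate F3.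
- The pair is taken through the olefination of step 7, which gives 15 and the (3S) Julia product F4.
- The methylation of step 8 then gives 17 and the (3S,5S,7R) ethyl ester F5.
- In place of LiOH, the ester pair is treated with a lipase taken from a screening panel for its preference for 17 (pH 7 buffer/MTBE). The enzyme reads the stereocentre two atoms from the ester, so acid 19 is extracted away from unreacted F5.
- If the panel offers only enzymes that prefer F5, the recovered 17 goes through step 9.

**Step 8.** The peroxycarbenium ion may lose a proton, fragment at the O–O bond, or be trapped by the C10=C11 alkene. The facial bias may also be modest.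

The fallback brings the C5 methyl in as the former methylene carbon by radical chemistry, before the styrene is present. It sets out from 5 and comes back at 17.
- Mukaiyama–Isayama hydroperoxysilylation (Co(thd)2, O2, Et3SiH, 1,2-dichloroethane) delivers hydrogen to the unhindered CH2 of the 1,1-disubstituted alkene in preference to the prenyl group. This gives the triethylsilyl peroxide F6 as both C5 epimers.
- Dilute HCl in THF/H2O frees the tertiary hydroperoxide F7.
- The squaramide-catalysed peroxa-Michael addition (pseudo-enantiomer giving 3R) converts the 5R epimer into the cis-dioxolane prenyl ester F8 and the 5S epimer into the trans isomer F9, which is removed on silica.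
- Ozonolysis of F8 with Me2S work-up gives the aldehyde F10.
- Julia–Kocienski olefination of F10 with 13 gives 17.

**Step 2.** The ester-bearing π-allyl palladium species may couple at the α-carbon or scramble the enoate geometry.

The fallback reverses the polarity of the coupling. It sets out from alkenylalane 4 and comes back at 5.
- Alkenylalane 4 is quenched with N-bromosuccinimide (THF, −78 to 0 °C) to give (4R)-2-bromo-4,8-dimethylnona-1,7-diene F1.
- Ethyl 3-methylbut-2-enoate is converted with LiN(i-Pr)2 and Me3SiCl into [(1-ethoxy-3-methylbuta-1,3-dien-1-yl)oxy]trimethylsilane F2.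
- Palladium-catalysed γ-alkenylation of the silyl dienolate (Pd(dba)2, P(t-Bu)3, ZnF2, DMF, 80 °C) joins F1 and F2 at the γ-carbon to give 5 as the E-enoate.

## Further compounds
F1 | step 2 | (4R)-2-bromo-4,8-dimethylnona-1,7-diene | C[C@H](CCC=C(C)C)CC(Br)=C
F2 | step 2 | [(1-ethoxy-3-methylbuta-1,3-dien-1-yl)oxy]trimethylsilane | CCOC(=CC(C)=C)O[Si](C)(C)C
F3 | step 3 | ethyl 2-[(3S)-5-methoxy-3-methyl-5-[(2R)-2-methyl-5-oxopentyl]-1,2-dioxolan-3-yl]acetate (both C5 epimers) | C[C@H](CCC=O)CC1(OC)C[C@@](C)(CC(=O)OCC)OO1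
F4 | step 3 | ethyl 2-[(3S)-5-methoxy-3-methyl-5-[(2R,5E,9E)-2-methyl-10-phenyldeca-5,9-dien-1-yl]-1,2-dioxolan-3-yl]acetate (both C5 epimers) | C[C@H](CC/C=C/CC/C=C/c1ccccc1)CC1(OC)C[C@@](C)(CC(=O)OCC)OO1
F5 | step 3 | ethyl 2-[(3S,5S)-3,5-dimethyl-5-[(2R,5E,9E)-2-methyl-10-phenyldeca-5,9-dien-1-yl]-1,2-dioxolan-3-yl]acetate | C[C@H](CC/C=C/CC/C=C/c1ccccc1)C[C@@]1(C)C[C@@](C)(CC(=O)OCC)OO1
F6 | step 8 | ethyl (2E,7R)-3,5,7,11-tetramethyl-5-[(triethylsilyl)peroxy]dodeca-2,10-dienoate (both C5 epimers) | C[C@H](CCC=C(C)C)CC(C)(OO[Si](CC)(CC)CC)C/C(C)=C/C(=O)OCC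
F7 | step 8 | ethyl (2E,7R)-5-hydroperoxy-3,5,7,11-tetramethyldodeca-2,10-dienoate (both C5 epimers) | C[C@H](CCC=C(C)C)CC(C)(OO)C/C(C)=C/C(=O)OCC
F8 | step 8 | ethyl 2-[(3R,5R)-5-[(2R)-2,6-dimethylhept-5-en-1-yl]-3,5-dimethyl-1,2-dioxolan-3-yl]acetate | C[C@H](CCC=C(C)C)C[C@]1(C)C[C@](C)(CC(=O)OCC)OO1
F9 | step 8 | ethyl 2-[(3R,5S)-5-[(2R)-2,6-dimethylhept-5-en-1-yl]-3,5-dimethyl-1,2-dioxolan-3-yl]acetate | C[C@H](CCC=C(C)C)C[C@@]1(C)C[C@](C)(CC(=O)OCC)OO1
F10 | step 8 | ethyl 2-[(3R,5R)-3,5-dimethyl-5-[(2R)-2-methyl-5-oxopentyl]-1,2-dioxolan-3-yl]acetate | C[C@H](CCC=O)C[C@]1(C)C[C@](C)(CC(=O)OCC)OO1
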